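The cyclohexene ring is read as a Diels–Alder retron: its tetrasubstituted C5=C10 alkene lies between the oxygenated C6 and the C9 methylene (locants defined below). An enantioselective endo [4+2] cycloaddition of a citronellal-derived (E)-1-silyloxy diene (C9=C10–C5=C6) with a (Z)-β-boryl enone (C7=C8) forms C8–C9 and C6–C7 in one operation and sets C6, C7 and C8. Boron stands in for the lactone oxygen at C8, so the dienophile stays a configurationally fixed cis-enone. The acetyl group then becomes the α-methylene lactone by carbonylation of its enol triflate. After acylation of the primary hydroxyl, the all-cis C6 oxygen is inverted by Mitsunobu esterification with isobutyric acid.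

Key step: step 8

Remarks and assumptions:
- Locants C1–C15 follow eudesmanolide-type numbering: lactone C12(=O)–C11(=C13H2) fused at C7–C8; ring alkene C5=C10 with C14 on C10; side chain C4(C15)–C3–C2–C1–O.
- The (S)-configured oxazaborolidine is assumed to shield the enone face so that the enantiomeric series drawn for 13 results; if the sense proves opposite, the (R)-catalyst is used with nothing else changed.
- Commercial (S)-citronellal of high enantiomeric purity is assumed.

Step 1
Reactants: 1 (S)-citronellal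
Product: 2 citronellal trimethylsilyl enol ether (E/Z mixture)
Conditions: TMSCl, Et3N, DMF, 80 °C
Reagents that add atoms: chlorotrimethylsilane, C[Si](C)(C)Cl
Why: Amine-mediated enolisation and O-silylation of the aldehyde (silyl enol ether formation) should give the enol silane without touching the C4 stereocentre, whose hydrogen is not α to the carbonyl.

Step 2
Reactants: 2 citronellal trimethylsilyl enol ether; 3 2,2-dimethoxypropane
Product: 5 (3S)-3,7-dimethyl-2-(propan-2-ylidene)oct-6-enal, via β-methoxy aldehyde 4 (not isolated)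
Conditions: TMSOTf (5 mol %), CH2Cl2, −78 °C; then DBU, rt
Reagents that add atoms: none
Why: Mukaiyama-type aldol addition of the enol silane to the oxocarbenium ion of the ketal (acetals are activated by TMSOTf, the product aldehyde is not) followed by E1cB loss of methanol should give the conjugated tetrasubstituted enal; the C4 hydrogen is cross-conjugated and not acidic, so the stereocentre is kept.

Step 3
Reactants: 5 (3S)-3,7-dimethyl-2-(propan-2-ylidene)oct-6-enal
Product: 7 (3S)-3-methyl-2-(propan-2-ylidene)hexane-1,6-diol, via dialdehyde 6 (not isolated)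
Conditions: O3, CH2Cl2/MeOH, −78 °C (Sudan Red 7B end-point); Me2S; then NaBH4, 0 °C
Reagents that add atoms: ozone, [O-][O+]=O
Why: Ozonolysis with reductive work-up; ozone should cleave the electron-rich isolated trisubstituted alkene far faster than the deactivated, tetrasubstituted enal alkene, and borohydride then reduces both aldehydes.

Step 4
Reactants: 7 (3S)-3-methyl-2-(propan-2-ylidene)hexane-1,6-diol
Product: 8 (3S)-6-hydroxy-3-methyl-2-(propan-2-ylidene)hexanal
Conditions: MnO2, CH2Cl2, rt
Reagents that add atoms: none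
Why: Chemoselective allylic oxidation: MnO2 should oxidise only the allylic primary alcohol and leave the saturated one.

Step 5
Reactants: 8 (3S)-6-hydroxy-3-methyl-2-(propan-2-ylidene)hexanal
Product: 9 (1E,3S)-1,6-bis[(tert-butyldimethylsilyl)oxy]-3-methyl-2-(prop-1-en-2-yl)hex-1-ene
Conditions: TBSOTf (2.4 equiv), Et3N, CH2Cl2, 0 °C → rt
Reagents that add atoms: tert-butyldimethylsilyl triflate, CC(C)(C)[Si](C)(C)OS(=O)(=O)C(F)(F)F
Why: Silylation of the alcohol and silyl dienol ether formation (O-silylation of the enal, γ-deprotonation by Et3N); the s-trans enal, which keeps oxygen away from the cis γ-methyl (A(1,3) strain), should lead mainly to the E enol ether with oxygen in the outside position.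

Step 6
Reactants: 10 but-3-yn-2-one
Product: 11 (Z)-4-iodobut-3-en-2-one
Conditions: NaI, AcOH, rt
Reagents that add atoms: sodium iodide, [Na+].[I-]
Why: Hydroiodination of an electron-poor alkyne: conjugate addition of iodide and protonation of the allenolate anti to iodine should give the kinetic Z-β-iodoenone.

Step 7
Reactants: 11 (Z)-4-iodobut-3-en-2-one
Product: 12 (Z)-4-(4,4,5,5-tetramethyl-1,3,2-dioxaborolan-2-yl)but-3-en-2-one
Conditions: B2pin2, PdCl2(PPh3)2 (3 mol %), PPh3, KOPh, toluene, 50 °C
Reagents that add atoms: bis(pinacolato)diboron, CC1(C)OB(OC1(C)C)B1OC(C)(C)C(C)(C)O1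
Why: Miyaura borylation: oxidative addition of the alkenyl iodide to zerovalent palladium, transmetalation with the diboron and reductive elimination should replace iodine by boron with retention of the Z geometry under mild, weakly basic conditions.

Step 8
Reactants: 9 (1E,3S)-silyloxy diene; 12 (Z)-β-boryl enone
Product: 13 1-[(1R,2R,6R)-2-[(tert-butyldimethylsilyl)oxy]-3-[(2S)-5-[(tert-butyldimethylsilyl)oxy]pentan-2-yl]-4-methyl-6-(4,4,5,5-tetramethyl-1,3,2-dioxaborolan-2-yl)cyclohex-3-en-1-yl]ethan-1-one (silyloxy, acetyl and boryl groups all cis)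
Conditions: (S)-B-(o-tolyl)-α,α-diphenylprolinol oxazaborolidine·HNTf2 (20 mol %), CH2Cl2, −78 → −20 °C
Reagents that add atoms: none
Why: Concerted, asynchronous normal-demand [4+2] cycloaddition of the silyloxy diene (HOMO) with the enone bound through its carbonyl oxygen to the cationic oxazaborolidine (LUMO); the closest known type is the chiral oxazaborolidinium-catalysed Diels–Alder reaction of acyclic enones with 1-oxygenated dienes. The carbocycle is closed by the cycloaddition itself, bonds C8–C9 and C6–C7 forming suprafacially on both partners. C7 and C8 should come out cis because the Z-dienophile adds stereospecifically; C6 should come out cis to the acetyl group because the E-diene (silyloxy group outside) reacts through the endo transition state; the absolute sense at all three is set by the catalyst, which shields one face of the coordinated enone, while the remote C4 centre is a spectator. The step needs regio-, endo-, facial and periselectivity: the 1-silyloxy group makes C9 the nucleophilic terminus that attacks the boron-bearing β-carbon C8, so the acetyl-bearing C7 bonds to C6; the Lewis-acid-bound acetyl group directs endo; the hindered trisubstituted enol ether C5=C6 is a poor 2π partner for hetero-Diels–Alder or Mukaiyama–Michael side reactions. Boron is not a π-donor, so unlike an enol ether or enol ester at C8 it leaves the enone LUMO low and the Z geometry fixed.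

Step 9
Reactants: 13 cycloadduct methyl ketone
Product: 15 1-[(1R,2R,6R)-2-[(tert-butyldimethylsilyl)oxy]-3-[(2S)-5-[(tert-butyldimethylsilyl)oxy]pentan-2-yl]-4-methyl-6-(4,4,5,5-tetramethyl-1,3,2-dioxaborolan-2-yl)cyclohex-3-en-1-yl]ethenyl trifluoromethanesulfonate, via potassium enolate 14 (not isolated)
Conditions: KN(SiMe3)2, THF, −78 °C; then PhNTf2, −78 → 0 °C
Reagents that add atoms: N-phenylbis(trifluoromethanesulfonimide), O=S(=O)(N(c1ccccc1)S(=O)(=O)C(F)(F)F)C(F)(F)F
Why: Kinetic enol triflate formation: the bulky amide should remove a methyl proton and not the hindered C7 methine, and the methyl-side enolate cannot expel the β-silyloxy or β-boryl group before it is trapped on oxygen.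

Step 10
Reactants: 15 enol triflate boronate
Product: 16 1-[(1R,2R,6R)-2-[(tert-butyldimethylsilyl)oxy]-3-[(2S)-5-[(tert-butyldimethylsilyl)oxy]pentan-2-yl]-6-hydroxy-4-methylcyclohex-3-en-1-yl]ethenyl trifluoromethanesulfonate
Conditions: NaBO3·4H2O, THF/H2O, rt
Reagents that add atoms: sodium perborate (anion drawn without water of crystallisation), [Na+].[Na+].O[B-]1(O)OO[B-](O)(O)OO1
Why: Oxidation of a secondary alkylboronate: carbon migrates from boron to oxygen with retention at C8, under conditions mild enough for the enol triflate, the silyl ethers and the tetrasubstituted alkene.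

Step 11
Reactants: 16 hydroxy enol triflate
Product: 17 (3aR,4R,7aR)-4-[(tert-butyldimethylsilyl)oxy]-5-[(2S)-5-[(tert-butyldimethylsilyl)oxy]pentan-2-yl]-6-methyl-3-methylidene-3a,4,7,7a-tetrahydro-1-benzofuran-2(3H)-one
Conditions: Pd(PPh3)4 (10 mol %), CO (1 atm), Bu3N, LiCl, MeCN, 65 °C
Reagents that add atoms: carbon monoxide, [C-]#[O+]
Why: Palladium-catalysed carbonylative lactonisation: oxidative addition of the enol triflate to zerovalent palladium, CO insertion and capture of the acylpalladium by the cis C8 hydroxyl should close the cis-fused α-methylene-γ-butyrolactone.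

Step 12
Reactants: 17 bis-silyl ether lactone
Product: 18 (3aS,4R,7aR)-4-hydroxy-5-[(2S)-5-hydroxypentan-2-yl]-6-methyl-3-methylidene-3a,4,7,7a-tetrahydro-1-benzofuran-2(3H)-one (C6 hydroxyl cis to the lactone)
Conditions: HF·pyridine, pyridine/THF, 0 °C → rt
Reagents that add atoms: none
Why: Fluoride-mediated desilylation under weakly acidic, non-basic conditions should free both hydroxyls without conjugate addition to the methylene lactone and without base-induced translactonisation to the C6 oxygen.

Step 13
Reactants: 18 diol lactone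
Product: 19 (4S)-4-[(3aS,4R,7aR)-4-hydroxy-6-methyl-3-methylidene-2-oxo-2,3,3a,4,7,7a-hexahydro-1-benzofuran-5-yl]pentyl 2-methylpropanoate
Conditions: i-PrCOCl (1.05 equiv), 2,4,6-collidine, CH2Cl2, −78 °C
Reagents that add atoms: isobutyryl chloride, CC(C)C(=O)Cl
Why: Chemoselective O-acylation: with one equivalent of acyl chloride and a hindered base at low temperature the unhindered primary hydroxyl should be esterified far faster than the secondary allylic C6 hydroxyl, which is flanked by the tetrasubstituted alkene and the ring fusion, and no stereocentre is touched.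

Step 14
Reactants: 19 mono-isobutyrate alcohol; 20 isobutyric acid
Product: 21 (3aR,4S,7aR)-6-methyl-3-methylidene-5-[(2S)-5-(2-methylpropanoyloxy)pentan-2-yl]-2-oxo-2,3,3a,4,7,7a-hexahydro-1-benzofuran-4-yl 2-methylpropanoate
Conditions: PPh3, DIAD, toluene, 0 °C → rt
Reagents that add atoms: none
Why: Mitsunobu esterification: the C6 hydroxyl is activated as its alkoxyphosphonium ion and displaced by isobutyrate in an SN2 reaction with inversion from the open face anti to the lactone, which should turn the cis C6–O of the cycloadduct into the trans C6 ester of the target.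

Compound list
1 | (S)-citronellal, (3S)-3,7-dimethyloct-6-enal | O=CC[C@@H](C)CCC=C(C)C | starting material
2 | trimethyl{[(3S)-3,7-dimethylocta-1,6-dien-1-yl]oxy}silane (E/Z mixture) | C[Si](C)(C)OC=C[C@@H](C)CCC=C(C)C | intermediate
3 | 2,2-dimethoxypropane | COC(C)(C)OC | starting material
4 | (3S)-2-(2-methoxypropan-2-yl)-3,7-dimethyloct-6-enal (both C2 epimers) | COC(C)(C)C(C=O)[C@@H](C)CCC=C(C)C | intermediate (not isolated)
5 | (3S)-3,7-dimethyl-2-(propan-2-ylidene)oct-6-enal | O=CC(=C(C)C)[C@@H](C)CCC=C(C)C | intermediate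
6 | (3S)-3-methyl-2-(propan-2-ylidene)hexanedial | O=CC(=C(C)C)[C@@H](C)CCC=O | intermediate (not isolated)
7 | (3S)-3-methyl-2-(propan-2-ylidene)hexane-1,6-diol | OCC(=C(C)C)[C@@H](C)CCCO | intermediate
8 | (3S)-6-hydroxy-3-methyl-2-(propan-2-ylidene)hexanal | O=CC(=C(C)C)[C@@H](C)CCCO | intermediate
9 | (1E,3S)-1,6-bis[(tert-butyldimethylsilyl)oxy]-3-methyl-2-(prop-1-en-2-yl)hex-1-ene | C=C(C)/C(=C/O[Si](C)(C)C(C)(C)C)[C@@H](C)CCCO[Si](C)(C)C(C)(C)C | intermediate
10 | but-3-yn-2-one | CC(=O)C#C | starting material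
11 | (Z)-4-iodobut-3-en-2-one | CC(=O)/C=C\I | intermediate
12 | (Z)-4-(4,4,5,5-tetramethyl-1,3,2-dioxaborolan-2-yl)but-3-en-2-one | CC(=O)/C=C\B1OC(C)(C)C(C)(C)O1 | intermediate
13 | 1-[(1R,2R,6R)-2-[(tert-butyldimethylsilyl)oxy]-3-[(2S)-5-[(tert-butyldimethylsilyl)oxy]pentan-2-yl]-4-methyl-6-(4,4,5,5-tetramethyl-1,3,2-dioxaborolan-2-yl)cyclohex-3-en-1-yl]ethan-1-one | CC(=O)[C@@H]1[C@H](B2OC(C)(C)C(C)(C)O2)CC(C)=C([C@@H](C)CCCO[Si](C)(C)C(C)(C)C)[C@@H]1O[Si](C)(C)C(C)(C)C | intermediate
14 | potassium enolate of 13 (methyl side) | [K+].C=C([O-])[C@@H]1[C@H](B2OC(C)(C)C(C)(C)O2)CC(C)=C([C@@H](C)CCCO[Si](C)(C)C(C)(C)C)[C@@H]1O[Si](C)(C)C(C)(C)C | intermediate (not isolated)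
15 | 1-[(1R,2R,6R)-2-[(tert-butyldimethylsilyl)oxy]-3-[(2S)-5-[(tert-butyldimethylsilyl)oxy]pentan-2-yl]-4-methyl-6-(4,4,5,5-tetramethyl-1,3,2-dioxaborolan-2-yl)cyclohex-3-en-1-yl]ethenyl trifluoromethanesulfonate | C=C(OS(=O)(=O)C(F)(F)F)[C@@H]1[C@H](B2OC(C)(C)C(C)(C)O2)CC(C)=C([C@@H](C)CCCO[Si](C)(C)C(C)(C)C)[C@@H]1O[Si](C)(C)C(C)(C)C | intermediate
16 | 1-[(1R,2R,6R)-2-[(tert-butyldimethylsilyl)oxy]-3-[(2S)-5-[(tert-butyldimethylsilyl)oxy]pentan-2-yl]-6-hydroxy-4-methylcyclohex-3-en-1-yl]ethenyl trifluoromethanesulfonate | C=C(OS(=O)(=O)C(F)(F)F)[C@@H]1[C@H](O)CC(C)=C([C@@H](C)CCCO[Si](C)(C)C(C)(C)C)[C@@H]1O[Si](C)(C)C(C)(C)C | intermediate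
17 | (3aR,4R,7aR)-4-[(tert-butyldimethylsilyl)oxy]-5-[(2S)-5-[(tert-butyldimethylsilyl)oxy]pentan-2-yl]-6-methyl-3-methylidene-3a,4,7,7a-tetrahydro-1-benzofuran-2(3H)-one | C=C1C(=O)O[C@@H]2CC(C)=C([C@@H](C)CCCO[Si](C)(C)C(C)(C)C)[C@H](O[Si](C)(C)C(C)(C)C)[C@H]12 | intermediate
18 | (3aS,4R,7aR)-4-hydroxy-5-[(2S)-5-hydroxypentan-2-yl]-6-methyl-3-methylidene-3a,4,7,7a-tetrahydro-1-benzofuran-2(3H)-one | C=C1C(=O)O[C@@H]2CC(C)=C([C@@H](C)CCCO)[C@H](O)[C@H]12 | intermediate
19 | (4S)-4-[(3aS,4R,7aR)-4-hydroxy-6-methyl-3-methylidene-2-oxo-2,3,3a,4,7,7a-hexahydro-1-benzofuran-5-yl]pentyl 2-methylpropanoate | C=C1C(=O)O[C@@H]2CC(C)=C([C@@H](C)CCCOC(=O)C(C)C)[C@H](O)[C@H]12 | intermediate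
20 | isobutyric acid (2-methylpropanoic acid) | CC(C)C(=O)O | starting material
21 | (3aR,4S,7aR)-6-methyl-3-methylidene-5-[(2S)-5-(2-methylpropanoyloxy)pentan-2-yl]-2-oxo-2,3,3a,4,7,7a-hexahydro-1-benzofuran-4-yl 2-methylpropanoate | C=C1C(=O)O[C@@H]2CC(C)=C([C@@H](C)CCCOC(=O)C(C)C)[C@@H](OC(=O)C(C)C)[C@H]12 | target

Total step count: 14. Longest linear sequence: 12 steps (steps 1–5 and 8–14); steps 6–7 prepare the dienophile.

Steps most likely to fail

Step 8. The endo preference may be eroded or reversed, because the cis boryl group crowds the endo transition state; this would deliver the C6 epimer. The silyl ether at C6 lets that material converge on the target. From 9 and 12, the cycloaddition would then give the exo cycloadduct F1, the C6 epimer of 13. It is taken through the same triflation, perborate oxidation, carbonylative lactonisation and desilylation, giving the enol triflate F2, the alcohol F3, the lactone F4 and the diol F5. In the diol F5 the C6 hydroxyl is already trans to C7, so both hydroxyls are acylated with retention (isobutyric anhydride, DMAP, pyridine) and no Mitsunobu inversion is needed; the sequence returns at 21.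

Step 7. The Z geometry may be lost through isomerisation of the β-acyl alkenylpalladium intermediate, or the iodide may be reduced. The fallback avoids any alkenylpalladium species and sets out from 10. Ketalisation (1,2-bis(trimethylsilyloxy)ethane, TMSOTf cat., −78 °C) gives 2-ethynyl-2-methyl-1,3-dioxolane F6. C-Borylation (n-BuLi, then i-PrOBpin) gives the alkynylboronate F7. Cis-semireduction by hydroboration with Cy2BH and protonolysis with AcOH gives the (Z)-alkenylboronate ketal F8. Mild deketalisation (PPTS, acetone/H2O) returns at 12.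

Step 14. E2 elimination towards the conjugated triene, or sluggish displacement at the hindered allylic C6 alkoxyphosphonium ion, may compete with inversion. The fallback replaces the in-situ phosphonium activation by an isolated sulfonate and a naked carboxylate, and sets out from 19. The C6 hydroxyl is converted into the chloromethanesulfonate F9 (ClCH2SO2Cl, pyridine, 0 °C). SN2 displacement with cesium isobutyrate and 18-crown-6 in toluene, with inversion at C6, returns at 21.

Further compounds
F1 | step 8 | 1-[(1R,2S,6R)-2-[(tert-butyldimethylsilyl)oxy]-3-[(2S)-5-[(tert-butyldimethylsilyl)oxy]pentan-2-yl]-4-methyl-6-(4,4,5,5-tetramethyl-1,3,2-dioxaborolan-2-yl)cyclohex-3-en-1-yl]ethan-1-one (C6 epimer of 13, silyloxy trans to acetyl) | CC(=O)[C@@H]1[C@H](B2OC(C)(C)C(C)(C)O2)CC(C)=C([C@@H](C)CCCO[Si](C)(C)C(C)(C)C)[C@H]1O[Si](C)(C)C(C)(C)C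
F2 | step 8 | enol triflate of F1 (C6 epimer of 15) | C=C(OS(=O)(=O)C(F)(F)F)[C@@H]1[C@H](B2OC(C)(C)C(C)(C)O2)CC(C)=C([C@@H](C)CCCO[Si](C)(C)C(C)(C)C)[C@H]1O[Si](C)(C)C(C)(C)C
F3 | step 8 | C8 alcohol from F2 (C6 epimer of 16) | C=C(OS(=O)(=O)C(F)(F)F)[C@@H]1[C@H](O)CC(C)=C([C@@H](C)CCCO[Si](C)(C)C(C)(C)C)[C@H]1O[Si](C)(C)C(C)(C)C
F4 | step 8 | (3aR,4S,7aR)-4-[(tert-butyldimethylsilyl)oxy]-5-[(2S)-5-[(tert-butyldimethylsilyl)oxy]pentan-2-yl]-6-methyl-3-methylidene-3a,4,7,7a-tetrahydro-1-benzofuran-2(3H)-one (C6 epimer of 17) | C=C1C(=O)O[C@@H]2CC(C)=C([C@@H](C)CCCO[Si](C)(C)C(C)(C)C)[C@@H](O[Si](C)(C)C(C)(C)C)[C@H]12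
F5 | step 8 | (3aS,4S,7aR)-4-hydroxy-5-[(2S)-5-hydroxypentan-2-yl]-6-methyl-3-methylidene-3a,4,7,7a-tetrahydro-1-benzofuran-2(3H)-one (C6 epimer of 18) | C=C1C(=O)O[C@@H]2CC(C)=C([C@@H](C)CCCO)[C@@H](O)[C@H]12
F6 | step 7 | 2-ethynyl-2-methyl-1,3-dioxolane | CC1(C#C)OCCO1
F7 | step 7 | 4,4,5,5-tetramethyl-2-[(2-methyl-1,3-dioxolan-2-yl)ethynyl]-1,3,2-dioxaborolane | CC1(C#CB2OC(C)(C)C(C)(C)O2)OCCO1
F8 | step 7 | 4,4,5,5-tetramethyl-2-[(Z)-2-(2-methyl-1,3-dioxolan-2-yl)ethenyl]-1,3,2-dioxaborolane | CC1(/C=C\B2OC(C)(C)C(C)(C)O2)OCCO1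
F9 | step 14 | C6 chloromethanesulfonate of 19 (sulfonate cis to the lactone) | C=C1C(=O)O[C@@H]2CC(C)=C([C@@H](C)CCCOC(=O)C(C)C)[C@H](OS(=O)(=O)CCl)[C@H]12
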